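## Analysis of the target

The target is a 3a,4,5,7a-tetrahydro-1H-indene: a cyclopentene (C1, C2=C3, C3a, C7a) trans-fused to a cyclohexene (C4, C5, C6=C7). Methyl groups sit on C1, C3, C4 and C7; C5 carries ethyl and the (1E,3E)-4-phenylbuta-1,3-dienyl chain (C1′ to C4′); C4 carries the carboxyl carbon (C8). These locants are used for the same carbons in every intermediate.

There are five contiguous stereocentres, (1R,3aR,4R,5S,7aS). H-3a and H-7a are trans, and the C1 methyl and the C3a–C4 bond are both trans to the C7a–C7 bond. At the vicinal quaternary carbons the carboxyl (C4) and the dienyl (C5) are cis to each other and to H-3a, with the C4 methyl and the ethyl on the other face.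

The phenyl diene is sensitive to acid, light and oxidants. The γ,δ-unsaturated acid would close onto C7 as a bridged lactone under strong acid. The only heteroatoms are those of the acid, so there is nothing to direct reagents in the finished skeleton.

The main difficulty is the pair of adjacent quaternary centres on a trans-fused bicycle, which must be set relative to three ring stereocentres and in one absolute sense.

The strategy rests on the cyclopentene. C1–C2=C3, with methyls on C1 and C3, is a three-carbon unit that bridges C7a and C3a, and both of those carbons carry a carbon that can be a carbonyl (C7 and C4). The ring is therefore the retron of a [3+2] union of a silyl-substituted 1,3-dimethylallene with a trans-1,2-diacyl alkene, and the allene axis can supply all absolute configuration.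

## Retrosynthetic reasoning

**C1′=C2′.** The diene is the most fragile part and is made last, from aldehyde 26 and phosphonate 27. C1′ sits on the quaternary C5, so the aldehyde cannot epimerise, and the olefination has only to give the (E)-alkene. The aldehyde is carried as dimethyl acetal 25. A C1′ alcohol would sit cis to the C4 carboxyl and close to a five-membered lactone as soon as it was freed.

**C4–C5, with C7–O.** Acid 25 is cut between the two quaternary carbons and traced to lactone 22 through silyl ketene acetal 23 and silyl ester 24. The [3,3] shift forms C4–C5, moves the alkene to C6=C7 and closes the cyclohexene. The six-membered lactone ties C7 to C4 through C7a–C3a, so only a boat-like array is possible. The C7 configuration then decides which face of C4 is attacked, and the alkene geometry decides C5. No other single bond formation sets both quaternary centres from stereochemistry that is easier to install.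

**The lactone oxygen and the two carbon groups on C7.** Lactone 22 comes from diol 20 by oxidation of the primary C8 alcohol. Diol 20 comes from enone 19 by addition of a methyl nucleophile to C7. Enone 19 comes from lactone 11 and alkenyllithium 18, made from iodide 17. In 11 the carbonyl is C7 and the ring oxygen is on C8, the reverse of 22. C7 is thus an acylating carbon that takes two different carbon groups in sequence, and C8 is released as the alcohol that is later oxidised. The order (alkenyl first, methyl second) is chosen so that Felkin–Anh addition places methyl on the face that 22 needs.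

**The alkenyl unit.** Iodide 17 is traced through aldehyde 16, alcohol 15 and acid 14 to diiodide 13 and malonate 12. The decarboxylative elimination that gives 14 places iodine trans to the remaining carboxyl, hence cis to ethyl. This is the geometry that the boat needs, and it is carried unchanged to 22.

**C2–Si, C8–O and C4–C8.** Lactone 11 comes from silyl lactone 10 by replacing silicon on C2 with hydrogen, done where no other acid-labile group is present. Lactone 10 comes from hydroxy ester 9, and 9 from alkene 8 by anti-Markovnikov hydration. Alkene 8 comes from ketone 7 by methylenation, which adds C8. The ketone is therefore homologated without strong base, and the new alcohol distinguishes the two carbonyl branches by closing onto the C7a ester.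

**C7a–C1 and C3a–C3 (key step).** Cyclopentene 7 is cut into enone 3 and allenylsilane 6. Both cyclopentene bonds and three stereocentres come in one step. The ketone and ester of 3 become the two differentiated handles at C3a and C7a. The forward reaction must attack the carbon β to the ketone, transfer the allene chirality anti to silicon, and place the C1 methyl trans to the ester.

**The two partners.** Enone 3 comes from ylide 1 and aldehyde 2 in one olefination. Allene 6 comes from mesylate 5 of the commercial silyl butynol 4 by anti SN2′ entry of a methyl group at the silyl-bearing alkyne carbon. This gives the same allene as silylation of a pentynol derivative would, and avoids a silyl anion.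

## Alternatives that were turned down

**Alternative 1:** The cut is at C4–C8 and C5–C1′, taken together as two bonds of a cyclobutane. In the forward step, enone A2 is irradiated with ketene acetal A3 to give the cis-fused photoadduct A1. The cyclobutanone released from its acetal is later cleaved between C8 and C1′.
- For: both quaternary centres and their cis relationship come in one step, enforced by the four-membered ring fusion, and photocycloaddition tolerates congestion.
- Against: the tetrasubstituted enone alkene reacts slowly, and facial control rests on one neighbouring stereocentre of A2. A1 contains nothing of the cyclopentene, so C1, C7a, C2=C3 and the methylated C6=C7 alkene would still have to be built beside a quaternary carbon. The regioselective cyclobutanone cleavage adds steps.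
- Comparison: on the C4/C5 problem it is stronger than the chosen route, because no strained pericyclic boat is needed. The chosen route offers in its place the C1/C3a/C7a triad and the absolute configuration from one allene axis, and fewer steps after the key step.

**Alternative 2:** The cut is at C5–C6, with the C1′=C2′ alkene arising in the same event. In the forward step, zerovalent palladium inserts into the C6–I bond of iodide A5, C6 adds to C5 (6-exo), and β-hydride loss from C2′ gives ester A4.
- For: ring closure, the C5 quaternary centre and the diene arise together, with no oxidation-state changes at C1′. This endgame is shorter than the chosen one.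
- Against: the C5 configuration depends on which rotamer about C4–C5 presents the alkene, with nothing to fix it. Insertion into a trisubstituted alkene beside a quaternary carbon is slow. A5 needs an acyclic quaternary C4 and a (Z)-iodoalkene on a cyclopentene that must still be made, and A4 ends in hydrolysis of a very hindered ester.
- Comparison: the chosen route fixes C5 by alkene geometry in a ring-constrained rearrangement, and provides the cyclopentene itself.

**Alternative 3:** The cut is at C4–C5 with C7–O. In the forward step, the silyl ketene acetal of lactone A7 rearranges through a boat to acid A6.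
- For: it creates both quaternary centres with relay from C7. It is as strong as the chosen route on this point, since the same rearrangement is step 16 here.
- Against, as the organising step: it presupposes A7 with C1, C3a, C7a and C7 already set, and does not say how the trans-substituted cyclopentene is obtained as one enantiomer. The silyloxymethyl group of A6 would also free an alcohol beside the cis carboxyl.
- Comparison: the chosen strategy supplies the missing cyclopentene and replaces the silyl ether by an acetal.

Key step: step 4

Remarks on the chemistry: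
- C4 is drawn without a descriptor from 9 to 22, because hydroboration gives both epimers and the centre is planarised in 23.
- The SMILES of allene 6 carries the tetrahedral mark on the central carbon, read over the four terminal substituents; this is the (S)-axis.
- Aldehyde 2 is taken as commercial and freshly depolymerised.

## Steps

**Step 1**
Reactants: 1 1-(triphenyl-λ5-phosphanylidene)propan-2-one; 2 methyl glyoxylate
Product: 3 methyl (E)-4-oxopent-2-enoate
Conditions: CH2Cl2, 0 °C → rt
Reagents that add atoms: none
Why: Wittig olefination of an aldehyde by a ketone-stabilised ylide, which gives the (E)-alkene and does not touch the ester.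

**Step 2**
Reactants: 4 (S)-4-(trimethylsilyl)but-3-yn-2-ol
Product: 5 (S)-4-(trimethylsilyl)but-3-yn-2-yl methanesulfonate
Conditions: MsCl, Et3N, CH2Cl2, −78 → 0 °C
Reagents that add atoms: methanesulfonyl chloride, CS(=O)(=O)Cl
Why: O-Sulfonylation of a secondary propargylic alcohol; only the O–S bond forms, so the carbinol configuration is retained.

**Step 3**
Reactants: 5 (S)-4-(trimethylsilyl)but-3-yn-2-yl methanesulfonate
Product: 6 (S)-trimethyl(penta-2,3-dien-2-yl)silane [(S)-2-(trimethylsilyl)penta-2,3-diene]
Conditions: MeMgCl, CuBr, LiBr, THF, −78 → −20 °C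
Reagents that add atoms: methylmagnesium chloride, C[Mg]Cl
Why: Anti SN2′ displacement of a propargylic sulfonate by a methylcopper reagent: methyl enters at the silyl-bearing alkyne carbon on the face opposite the leaving mesylate, so the (S)-centre of 5 becomes the (S)-axis of 6. Low temperature and a Grignard-derived monoalkylcopper limit electron-transfer racemisation of the allene.

**Step 4**
Reactants: 3 methyl (E)-4-oxopent-2-enoate; 6 (S)-trimethyl(penta-2,3-dien-2-yl)silane
Product: 7 methyl (1R,2R,5S)-2-acetyl-3,5-dimethyl-4-(trimethylsilyl)cyclopent-3-ene-1-carboxylate (ring C1, C2, C5 of this name are C7a, C3a, C1 of the target; all-trans)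
Conditions: TiCl4, CH2Cl2, −78 °C
Reagents that add atoms: none
Why: TiCl4 binds the ketone oxygen of 3, the more basic of its two carbonyls, which makes C7a (β to the ketone, α to the ester) the electrophilic carbon; the CH terminus of 6 attacks it anti to silicon (SE2′), the β-silyl vinyl cation undergoes a 1,2-silyl shift, and the titanium enolate carbon C3a bonds to the new cationic carbon C3, so that C7a–C1 and C3a–C3 form in this order. This is the Danheiser (trimethylsilyl)cyclopentene annulation, a stepwise cationic [3+2] reaction of allenylsilanes with α,β-unsaturated ketones. The one ring closes by attack of the enolate on a linear vinyl cation with the C2=C3 π bond kept inside the ring (formally 5-endo at a digonal carbon), which is easy because an empty in-plane orbital, not a π bond, is attacked. C1 is set by the allene axis alone: anti attack on the (S)-axis gives the C1 configuration of the target whichever face of 3 reacts. C7a is set relative to C1 in the same bond-forming event, through an open synclinal transition state in which the C1 methyl turns away from the ester on C7a (1,7a-trans). C3a follows from suprafacial addition across the (E)-alkene and, being α to the ketone, also rests in its more stable trans arrangement. The step needs attack at the ketone-activated carbon, complete anti chirality transfer and the trans topicity; these rest on the Lewis basicity of the ketone, the stereoelectronic anti preference of the C–Si bond and sterics, and since C3a and C7a are epimerisable α-carbonyl centres while C1 is not, all-trans 7 is also the most stable isomer of the set.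

**Step 5**
Reactants: 7 methyl (1R,2R,5S)-2-acetyl-3,5-dimethyl-4-(trimethylsilyl)cyclopent-3-ene-1-carboxylate
Product: 8 methyl (1R,2S,5S)-3,5-dimethyl-2-(prop-1-en-2-yl)-4-(trimethylsilyl)cyclopent-3-ene-1-carboxylate
Conditions: CH2Br2, Zn, TiCl4, THF/CH2Cl2, 0 °C → rt
Reagents that add atoms: dibromomethane, BrCBr
Why: Lombardo methylenation of the ketone; the reagent is not basic, so the allylic α-hydrogen on C3a is neither epimerised nor moved into conjugation, and the ester and the vinylsilane are left alone.

**Step 6**
Reactants: 8 methyl (1R,2S,5S)-3,5-dimethyl-2-(prop-1-en-2-yl)-4-(trimethylsilyl)cyclopent-3-ene-1-carboxylate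
Product: 10 (4RS,4aR,7S,7aR)-4,5,7-trimethyl-6-(trimethylsilyl)-4,4a,7,7a-tetrahydrocyclopenta[c]pyran-1(3H)-one, via hydroxy ester 9 (not isolated)
Conditions: 9-BBN, THF, 0 °C → rt; H2O2, aq NaOAc, 0 °C; then PPTS (cat.), PhH, 60 °C
Reagents that add atoms: hydrogen peroxide, OO
Why: Anti-Markovnikov hydroboration–oxidation, in which 9-BBN selects the 1,1-disubstituted alkene over the tetrasubstituted vinylsilane; the δ-hydroxy ester then closes to the six-membered lactone under mild acid. C4 forms as both epimers, which converge later.

**Step 7**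
Reactants: 10 (4RS,4aR,7S,7aR)-4,5,7-trimethyl-6-(trimethylsilyl)-4,4a,7,7a-tetrahydrocyclopenta[c]pyran-1(3H)-one
Product: 11 (4RS,4aR,7R,7aS)-4,5,7-trimethyl-4,4a,7,7a-tetrahydrocyclopenta[c]pyran-1(3H)-one
Conditions: CF3CO2H, CH2Cl2, 0 °C
Reagents that add atoms: none
Why: Protodesilylation of a vinylsilane: ipso protonation at C2 gives the tertiary β-silyl cation at C3, which loses silicon, so the alkene stays at C2=C3. The vinylsilane is far more easily protonated than the product alkene, and nothing else in 10 is acid-labile.

**Step 8**
Reactants: 12 diethyl 2-ethylpropanedioate (diethyl ethylmalonate)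
Product: 13 diethyl 2-(diiodomethyl)-2-ethylpropanedioate
Conditions: NaH, CHI3, Et2O, reflux
Reagents that add atoms: iodoform, IC(I)I
Why: Diiodomethylation of the malonate anion by iodoform, the standard entry to β-iodoacrylic acids.

**Step 9**
Reactants: 13 diethyl 2-(diiodomethyl)-2-ethylpropanedioate
Product: 14 (2E)-2-ethyl-3-iodoprop-2-enoic acid
Conditions: KOH, EtOH/H2O, reflux; then HCl
Reagents that add atoms: potassium hydroxide, [K+].[OH-]
Why: Saponification followed by decarboxylative anti elimination of iodide; iodine ends trans to the remaining carboxyl and cis to ethyl, which fixes the alkene geometry used in step 16.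

**Step 10**
Reactants: 14 (2E)-2-ethyl-3-iodoprop-2-enoic acid
Product: 15 (2E)-2-ethyl-3-iodoprop-2-en-1-ol
Conditions: LiAlH4, Et2O, 0 °C
Reagents that add atoms: none
Why: Hydride reduction of the acid to the allylic alcohol at low temperature, which leaves the vinylic C–I bond and the alkene geometry intact.

**Step 11**
Reactants: 15 (2E)-2-ethyl-3-iodoprop-2-en-1-ol
Product: 16 (2E)-2-ethyl-3-iodoprop-2-enal
Conditions: MnO2, CH2Cl2, rt
Reagents that add atoms: none
Why: Allylic oxidation with MnO2 stops at the enal and does not isomerise the alkene.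

**Step 12**
Reactants: 16 (2E)-2-ethyl-3-iodoprop-2-enal
Product: 17 (1E)-2-ethyl-1-iodo-3,3-dimethoxyprop-1-ene
Conditions: HC(OMe)3, MeOH, PPTS (cat.), rt
Reagents that add atoms: trimethyl orthoformate, COC(OC)OC; methanol, CO
Why: Acid-catalysed acetalisation with orthoformate as water scavenger. The acetal keeps C1′ at the aldehyde level, so that no free C1′ alcohol ever sits beside the C4 carboxyl.

**Step 13**
Reactants: 17 (1E)-2-ethyl-1-iodo-3,3-dimethoxyprop-1-ene; 11 (4RS,4aR,7R,7aS)-4,5,7-trimethyl-4,4a,7,7a-tetrahydrocyclopenta[c]pyran-1(3H)-one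
Product: 19 (2E)-3-ethyl-1-[(1S,2R,5R)-2-[(2RS)-1-hydroxypropan-2-yl]-3,5-dimethylcyclopent-3-en-1-yl]-4,4-dimethoxybut-2-en-1-one, via alkenyllithium 18 (not isolated)
Conditions: t-BuLi (2 equiv), Et2O, −78 °C; then 11, THF, −78 °C; aq NH4Cl
Reagents that add atoms: none
Why: Iodine–lithium exchange with retention of alkene geometry, then acyl substitution on the lactone. The lithium hemiketal is stable at −78 °C and releases the ketone only on work-up, so one alkenyl group is added; C8 is freed as the primary alcohol.

**Step 14**
Reactants: 19 (2E)-3-ethyl-1-[(1S,2R,5R)-2-[(2RS)-1-hydroxypropan-2-yl]-3,5-dimethylcyclopent-3-en-1-yl]-4,4-dimethoxybut-2-en-1-one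
Product: 20 (2S,3E)-4-ethyl-2-[(1S,2R,5R)-2-[(2RS)-1-hydroxypropan-2-yl]-3,5-dimethylcyclopent-3-en-1-yl]-5,5-dimethoxypent-3-en-2-ol
Conditions: MeLi, CeCl3, THF, −78 °C; aq NH4Cl
Reagents that add atoms: methyllithium, [Li]C
Why: 1,2-Addition of the organocerium reagent MeCeCl2 to the enone, without conjugate addition or enolisation. Felkin–Anh control, with the more substituted C3a perpendicular to the carbonyl and anti to the nucleophile, should bring methyl in from the face that gives (S) at C7 (carbinol C2 of 20).

**Step 15**
Reactants: 20 (2S,3E)-4-ethyl-2-[(1S,2R,5R)-2-[(2RS)-1-hydroxypropan-2-yl]-3,5-dimethylcyclopent-3-en-1-yl]-5,5-dimethoxypent-3-en-2-ol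
Product: 22 (1S,4RS,4aS,7R,7aS)-1-[(1E)-2-ethyl-3,3-dimethoxyprop-1-en-1-yl]-1,4,5,7-tetramethyl-4,4a,7,7a-tetrahydrocyclopenta[c]pyran-3(1H)-one, via lactol 21 (not isolated)
Conditions: TEMPO (cat.), PhI(OAc)2, NaHCO3, CH2Cl2, rt
Reagents that add atoms: none
Why: Oxidative lactonisation of a 1,5-diol: the primary alcohol is oxidised to the aldehyde, trapped by the tertiary hydroxyl as a lactol and oxidised again. The tertiary alcohol, the alkenes and the C7 configuration are not touched.

**Step 16**
Reactants: 22 (1S,4RS,4aS,7R,7aS)-1-[(1E)-2-ethyl-3,3-dimethoxyprop-1-en-1-yl]-1,4,5,7-tetramethyl-4,4a,7,7a-tetrahydrocyclopenta[c]pyran-3(1H)-one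
Product: 25 (1R,3aR,4R,5S,7aS)-5-(dimethoxymethyl)-5-ethyl-1,3,4,7-tetramethyl-3a,4,5,7a-tetrahydro-1H-indene-4-carboxylic acid, via silyl ketene acetal 23 (not isolated), via trimethylsilyl ester 24 (not isolated)
Conditions: LiN(iPr)2, THF, −78 °C; Me3SiCl/Et3N; → rt, then PhMe, 80–110 °C; dilute aq citric acid
Reagents that add atoms: none
Why: Ireland–Claisen rearrangement of a lactone silyl ketene acetal: the ring ties C7 to C4 through C7a–C3a, so only a boat-like [3,3] array is possible. The C7 alkenyl group, cis to H-7a, reaches the face of C4 that gives (4R) with the carboxyl cis to H-3a; in the boat the (E)-alkene places ethyl (cis to C7) on the side of the C4 methyl and the acetal carbon on the side of the carboxyl, giving (5S). C6=C7 forms as O–C7 breaks, and the mild acid work-up cleaves only the silyl ester.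

**Step 17**
Reactants: 25 (1R,3aR,4R,5S,7aS)-5-(dimethoxymethyl)-5-ethyl-1,3,4,7-tetramethyl-3a,4,5,7a-tetrahydro-1H-indene-4-carboxylic acid
Product: 26 (1R,3aR,4R,5S,7aS)-5-ethyl-5-formyl-1,3,4,7-tetramethyl-3a,4,5,7a-tetrahydro-1H-indene-4-carboxylic acid
Conditions: 1 M HCl, THF, rt
Reagents that add atoms: water, O
Why: Acid-catalysed acetal hydrolysis; the aldehyde has no α-hydrogen, and dilute acid at room temperature does not protonate the trisubstituted alkenes. The product may rest as its cyclic hydroxy-lactone tautomer, which base reopens.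

**Step 18**
Reactants: 26 (1R,3aR,4R,5S,7aS)-5-ethyl-5-formyl-1,3,4,7-tetramethyl-3a,4,5,7a-tetrahydro-1H-indene-4-carboxylic acid; 27 diethyl cinnamylphosphonate [diethyl (2E)-3-phenylprop-2-en-1-ylphosphonate]
Product: 28 (1R,3aR,4R,5S,7aS)-5-ethyl-1,3,4,7-tetramethyl-5-[(1E,3E)-4-phenylbuta-1,3-dien-1-yl]-3a,4,5,7a-tetrahydro-1H-indene-4-carboxylic acid (target)
Conditions: LiN(SiMe3)2 (excess), THF, −78 °C → rt; dilute HCl to pH 4
Reagents that add atoms: none
Why: Horner–Wadsworth–Emmons olefination with an allylic phosphonate anion: the hindered, non-enolisable aldehyde (as its carboxylate) should give the (E)-C1′=C2′ bond while the cinnamyl alkene keeps its geometry. No stereocentre is touched.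

## Compound list

1 | 1-(triphenyl-λ5-phosphanylidene)propan-2-one | CC(=O)C=P(c1ccccc1)(c1ccccc1)c1ccccc1 | starting material
2 | methyl glyoxylate | COC(=O)C=O | starting material
3 | methyl (E)-4-oxopent-2-enoate | CC(=O)/C=C/C(=O)OC | intermediate
4 | (S)-4-(trimethylsilyl)but-3-yn-2-ol | C[Si](C)(C)C#C[C@H](C)O | starting material
5 | (S)-4-(trimethylsilyl)but-3-yn-2-yl methanesulfonate | C[Si](C)(C)C#C[C@H](C)OS(C)(=O)=O | intermediate
6 | (S)-trimethyl(penta-2,3-dien-2-yl)silane | [H]C(C)=[C@]=C(C)[Si](C)(C)C | intermediate
7 | methyl (1R,2R,5S)-2-acetyl-3,5-dimethyl-4-(trimethylsilyl)cyclopent-3-ene-1-carboxylate | CC(=O)[C@H]1C(C)=C([Si](C)(C)C)[C@@H](C)[C@@H]1C(=O)OC | intermediate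
8 | methyl (1R,2S,5S)-3,5-dimethyl-2-(prop-1-en-2-yl)-4-(trimethylsilyl)cyclopent-3-ene-1-carboxylate | C=C(C)[C@H]1C(C)=C([Si](C)(C)C)[C@@H](C)[C@@H]1C(=O)OC | intermediate
9 | methyl (1R,2R,5S)-2-[(2RS)-1-hydroxypropan-2-yl]-3,5-dimethyl-4-(trimethylsilyl)cyclopent-3-ene-1-carboxylate | OCC(C)[C@H]1C(C)=C([Si](C)(C)C)[C@@H](C)[C@@H]1C(=O)OC | intermediate (not isolated)
10 | (4RS,4aR,7S,7aR)-4,5,7-trimethyl-6-(trimethylsilyl)-4,4a,7,7a-tetrahydrocyclopenta[c]pyran-1(3H)-one | O=C2OCC(C)[C@H]1C(C)=C([Si](C)(C)C)[C@@H](C)[C@@H]12 | intermediate
11 | (4RS,4aR,7R,7aS)-4,5,7-trimethyl-4,4a,7,7a-tetrahydrocyclopenta[c]pyran-1(3H)-one | O=C2OCC(C)[C@H]1C(C)=C[C@@H](C)[C@@H]12 | intermediate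
12 | diethyl 2-ethylpropanedioate | CCOC(=O)C(CC)C(=O)OCC | starting material
13 | diethyl 2-(diiodomethyl)-2-ethylpropanedioate | CCOC(=O)C(CC)(C(I)I)C(=O)OCC | intermediate
14 | (2E)-2-ethyl-3-iodoprop-2-enoic acid | I/C=C(\CC)C(=O)O | intermediate
15 | (2E)-2-ethyl-3-iodoprop-2-en-1-ol | I/C=C(\CC)CO | intermediate
16 | (2E)-2-ethyl-3-iodoprop-2-enal | I/C=C(\CC)C=O | intermediate
17 | (1E)-2-ethyl-1-iodo-3,3-dimethoxyprop-1-ene | I/C=C(\CC)C(OC)OC | intermediate
18 | [(1E)-2-ethyl-3,3-dimethoxyprop-1-en-1-yl]lithium | [Li]/C=C(\CC)C(OC)OC | intermediate (not isolated)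
19 | (2E)-3-ethyl-1-[(1S,2R,5R)-2-[(2RS)-1-hydroxypropan-2-yl]-3,5-dimethylcyclopent-3-en-1-yl]-4,4-dimethoxybut-2-en-1-one | OCC(C)[C@H]1C(C)=C[C@@H](C)[C@@H]1C(=O)/C=C(\CC)C(OC)OC | intermediate
20 | (2S,3E)-4-ethyl-2-[(1S,2R,5R)-2-[(2RS)-1-hydroxypropan-2-yl]-3,5-dimethylcyclopent-3-en-1-yl]-5,5-dimethoxypent-3-en-2-ol | OCC(C)[C@H]1C(C)=C[C@@H](C)[C@@H]1[C@@](C)(/C=C(\CC)C(OC)OC)O | intermediate
21 | lactol of 22 (3-hydroxy in place of 3-oxo; C1, C4a, C7, C7a as in 22) | OC2C(C)[C@H]1C(C)=C[C@@H](C)[C@@H]1[C@@](C)(/C=C(\CC)C(OC)OC)O2 | intermediate (not isolated)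
22 | (1S,4RS,4aS,7R,7aS)-1-[(1E)-2-ethyl-3,3-dimethoxyprop-1-en-1-yl]-1,4,5,7-tetramethyl-4,4a,7,7a-tetrahydrocyclopenta[c]pyran-3(1H)-one | O=C2C(C)[C@H]1C(C)=C[C@@H](C)[C@@H]1[C@@](C)(/C=C(\CC)C(OC)OC)O2 | intermediate
23 | trimethylsilyl ketene acetal of 22 (C8–OSiMe3, C4=C8; other centres as in 22) | C[Si](C)(C)OC2=C(C)[C@H]1C(C)=C[C@@H](C)[C@@H]1[C@@](C)(/C=C(\CC)C(OC)OC)O2 | intermediate (not isolated)
24 | trimethylsilyl (1R,3aR,4R,5S,7aS)-5-(dimethoxymethyl)-5-ethyl-1,3,4,7-tetramethyl-3a,4,5,7a-tetrahydro-1H-indene-4-carboxylate | CC[C@]1(C(OC)OC)C=C(C)[C@H]2[C@H](C)C=C(C)[C@@H]2[C@@]1(C)C(=O)O[Si](C)(C)C | intermediate (not isolated)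
25 | (1R,3aR,4R,5S,7aS)-5-(dimethoxymethyl)-5-ethyl-1,3,4,7-tetramethyl-3a,4,5,7a-tetrahydro-1H-indene-4-carboxylic acid | CC[C@]1(C(OC)OC)C=C(C)[C@H]2[C@H](C)C=C(C)[C@@H]2[C@@]1(C)C(=O)O | intermediate
26 | (1R,3aR,4R,5S,7aS)-5-ethyl-5-formyl-1,3,4,7-tetramethyl-3a,4,5,7a-tetrahydro-1H-indene-4-carboxylic acid | CC[C@]1(C=O)C=C(C)[C@H]2[C@H](C)C=C(C)[C@@H]2[C@@]1(C)C(=O)O | intermediate
27 | diethyl cinnamylphosphonate | CCOP(=O)(C/C=C/c1ccccc1)OCC | starting material
28 | (1R,3aR,4R,5S,7aS)-5-ethyl-1,3,4,7-tetramethyl-5-[(1E,3E)-4-phenylbuta-1,3-dien-1-yl]-3a,4,5,7a-tetrahydro-1H-indene-4-carboxylic acid | CC[C@]1(/C=C/C=C/c2ccccc2)C=C(C)[C@H]2[C@H](C)C=C(C)[C@@H]2[C@@]1(C)C(=O)O | target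

## Step count and risks

Total step count: 18. Longest linear sequence: 12 steps (from 4 through steps 2–7 and 13–18 to 28).

**Step 4 (key step).** The most likely failure is loss of regiocontrol. Both alkene carbons of 3 are acceptor positions, so activation through the ester would give the cyclopentene with ketone and ester interchanged. Erosion of the 1,7a-trans topicity in the open transition state is the second concern.

Fallback, setting out from 1 and 6 and returning at 7: the ester is replaced by a group that cannot direct. Wittig reaction of 1 with (tert-butyldimethylsilyloxy)acetaldehyde gives (E)-5-{[tert-butyl(dimethyl)silyl]oxy}pent-3-en-2-one F1. Annulation of F1 with 6 under the TiCl4 conditions gives the silyloxymethyl cyclopentene F2. Bu4NF frees the hydroxymethyl ketone F3. TEMPO with PhI(OAc)2 in aqueous MeCN oxidises F3 to the keto acid F4, and Me3SiCHN2 esterifies F4 to 7.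

**Step 14.** Facial selectivity at C7 may be poor or reversed, because the two ring carbons flanking C7a differ only in their more remote substituents. The epimeric diols would have to be separated at 20 or 22.

Fallback, setting out from 11 and returning at 20: the two nucleophiles are introduced in the opposite order. One equivalent of MeLi at −78 °C opens 11 to the hydroxy methyl ketone F5. CeCl3-mediated addition of 18 to F5 then gives 20, the same facial preference now delivering the alkenyl group instead of methyl.

**Step 16.** The boat may be hard to reach. The trans-fused cyclopentene holds the C7–C7a–C3a–C4 torsion near gauche and two quaternary centres form in an eclipsed array, so ionisation of the tertiary allylic C7–O bond or decomposition of the ketene acetal can compete.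

Fallback, setting out from 11 and returning at 25: the rearrangement is run on an open-chain ester and the ring is closed afterwards.
- Lactone 11 is opened with MeLi to the same ketone F5.
- Methylenation as in step 5 gives the isopropenyl alcohol F6.
- TEMPO with PhI(OAc)2 in aqueous MeCN gives the acid F7.
- Alkenyllithium 18 and formaldehyde give (2E)-3-ethyl-4,4-dimethoxybut-2-en-1-ol F8.
- Carbodiimide coupling of F7 with F8 gives the allyl ester F9.
- Ireland–Claisen rearrangement of F9 through a chair gives the C5-vinyl acid F10.
- Ring-closing metathesis of F10 with the second-generation Grubbs catalyst forms C6=C7 and gives 25.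

Stereocontrol at C4 and C5 would then rest on the ketene acetal geometry of an α-branched ester and on face selection by C3a, which is less secure than in the lactone.

**Step 18.** Addition to the aldehyde may be slow, because it is flanked by two quaternary carbons and tied up as the cyclic hydroxy-lactone tautomer. This would leave time for erosion of the (E)-selectivity.

Fallback, setting out from 26 and returning at 28: the C2′–C3′ bond is made by cross-coupling. Methylenation of 26 with Ph3P=CH2 gives the C5-vinyl acid F11. Heck coupling of F11 with (E)-(2-bromovinyl)benzene (Pd(OAc)2, P(o-tol)3, Et3N, MeCN, 80 °C) adds the styryl group at the terminal carbon and, after β-hydride loss, gives the (1E,3E)-diene of 28.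

## Further compounds

F1 | step 4 | (E)-5-{[tert-butyl(dimethyl)silyl]oxy}pent-3-en-2-one | CC(=O)/C=C/CO[Si](C)(C)C(C)(C)C
F2 | step 4 | analogue of 7 with CH2OSi(t-Bu)Me2 in place of CO2Me on C7a (all-trans, configuration as in 7) | CC(=O)[C@H]1C(C)=C([Si](C)(C)C)[C@@H](C)[C@@H]1CO[Si](C)(C)C(C)(C)C
F3 | step 4 | analogue of 7 with CH2OH in place of CO2Me on C7a | CC(=O)[C@H]1C(C)=C([Si](C)(C)C)[C@@H](C)[C@@H]1CO
F4 | step 4 | carboxylic acid corresponding to ester 7 | CC(=O)[C@H]1C(C)=C([Si](C)(C)C)[C@@H](C)[C@@H]1C(=O)O
F5 | step 14 | 1-[2-(1-hydroxypropan-2-yl)-3,5-dimethylcyclopent-3-en-1-yl]ethan-1-one (ring configuration as in 19) | OCC(C)[C@H]1C(C)=C[C@@H](C)[C@@H]1C(C)=O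
F6 | step 16 | 2-[2,4-dimethyl-5-(prop-1-en-2-yl)cyclopent-2-en-1-yl]propan-1-ol (ring configuration as in 19) | OCC(C)[C@H]1C(C)=C[C@@H](C)[C@@H]1C(C)=C
F7 | step 16 | 2-[2,4-dimethyl-5-(prop-1-en-2-yl)cyclopent-2-en-1-yl]propanoic acid | OC(=O)C(C)[C@H]1C(C)=C[C@@H](C)[C@@H]1C(C)=C
F8 | step 16 | (2E)-3-ethyl-4,4-dimethoxybut-2-en-1-ol | OC/C=C(\CC)C(OC)OC
F9 | step 16 | (2E)-3-ethyl-4,4-dimethoxybut-2-en-1-yl ester of F7 | CC(C(=O)OC/C=C(\CC)C(OC)OC)[C@H]1C(C)=C[C@@H](C)[C@@H]1C(C)=C
F10 | step 16 | open-chain acid with C4 and C5 as in 25, vinyl on C5 and isopropenyl on C7a | C=C[C@](CC)(C(OC)OC)[C@](C)(C(=O)O)[C@H]1C(C)=C[C@@H](C)[C@@H]1C(C)=C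
F11 | step 18 | 5-ethenyl analogue of 26 (vinyl in place of formyl on C5) | CC[C@]1(C=C)C=C(C)[C@H]2[C@H](C)C=C(C)[C@@H]2[C@@]1(C)C(=O)O
A1 | alternative 1 | cis-fused 1-ethyl-7,7-dimethoxy-6-methyl-5-{[tert-butyl(dimethyl)silyl]oxymethyl}bicyclo[4.2.0]octan-2-one | CC[C@@]12CC(OC)(OC)[C@]1(C)[C@@H](CO[Si](C)(C)C(C)(C)C)CCC2=O
A2 | alternative 1 | 4-{[tert-butyl(dimethyl)silyl]oxymethyl}-2-ethyl-3-methylcyclohex-2-en-1-one | CCC1=C(C)[C@@H](CO[Si](C)(C)C(C)(C)C)CCC1=O
A3 | alternative 1 | 1,1-dimethoxyethene | C=C(OC)OC
A4 | alternative 2 | methyl ester of 28 | CC[C@]1(/C=C/C=C/c2ccccc2)C=C(C)[C@H]2[C@H](C)C=C(C)[C@@H]2[C@@]1(C)C(=O)OC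
A5 | alternative 2 | Heck substrate: methyl ester with (Z)-2-iodo-1-methylvinyl on C7a and the C5=C1′ trisubstituted alkene (drawn E) on C4 | CC/C(=C\C/C=C/c1ccccc1)[C@](C)(C(=O)OC)[C@H]1C(C)=C[C@@H](C)[C@@H]1/C(C)=C\I
A6 | alternative 3 | 5-{[tert-butyl(dimethyl)silyl]oxymethyl} analogue of acid 25 | CC[C@]1(CO[Si](C)(C)C(C)(C)C)C=C(C)[C@H]2[C@H](C)C=C(C)[C@@H]2[C@@]1(C)C(=O)O
A7 | alternative 3 | analogue of lactone 22 with CH2OSi(t-Bu)Me2 in place of CH(OMe)2 | O=C2C(C)[C@H]1C(C)=C[C@@H](C)[C@@H]1[C@@](C)(/C=C(\CC)CO[Si](C)(C)C(C)(C)C)O2
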